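**Strategy.** Everything rests on breaking the bond between the angular lactone α-carbon (common to rings B, C and D) and the neighbouring ring C carbon that carries bromine. Ring D, the γ-lactone, has to be cis-fused to the cyclopentane ring B along the bond from this angular carbon to the ring-fusion CH, so an enolate at the angular carbon can bond only on the lactone face turned away from ring B. A samarium Reformatsky aldol therefore closes ring C, builds the quaternary centre with the trans B/C junction and sets the carbinol in one operation. Its precursor is a cis-fused α-bromo cyclopenta-γ-lactone with a 3-oxopropyl arm anti to ring B and a silyl-protected hydroxyethyl arm.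

Key step: step 11

Remark: rings are A (bromocyclohexanol), B (cyclopentane), C (bromocyclohexane) and D (γ-lactone); tricyclic compounds carry hydrindane locants (C3 arm-bearing carbon, C3a ring-fusion CH, C4 lactone C–O carbon, C7 carbinol or bromide carbon, C7a angular carbon, lactone bridge C8(=O)–O9 from C7a to C4); both enantiomers of the amine catalyst, the fructose-derived ketone catalyst and allyltrimethylsilane are taken as commercial.

Step 1
Reactants: 1 2-methylfuran
Product: 3 (2E)-4-oxopent-2-enal, via (2Z)-4-oxopent-2-enal 2 (not isolated)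
Conditions: NBS, NaHCO3, acetone–H2O, −15 °C; then pyridine, rt
Reagents that add atoms: water, O
Why: Oxidative furan ring opening: bromonium attack and hydrolysis unmask the cis ene-dione, which pyridine isomerises to the trans isomer needed for iminium catalysis; no stereocentre is formed.

Step 2
Reactants: 3 (2E)-4-oxopent-2-enal; 4 diethyl 2-(2-bromoethyl)propanedioate
Product: 6 diethyl (2S,3R)-2-acetyl-3-formylcyclopentane-1,1-dicarboxylate, via acyclic Michael adduct 5 (not isolated)
Conditions: (R)-2-[diphenyl(trimethylsilyloxy)methyl]pyrrolidine (20 mol %), 2,6-lutidine, CHCl3, 0 °C → rt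
Reagents that add atoms: none
Why: Organocatalytic Michael–α-alkylation cascade: the (R)-amine forms the E-iminium ion of the aldehyde, the malonate adds to the carbon next to the ketone on the face not covered by the diphenyl(silyloxy)methyl group (2S, the later ring-fusion CH), and the enamine so formed displaces bromide in a 5-exo-tet closure that puts formyl trans to acetyl (3R).

Step 3
Reactants: 6 diethyl (2S,3R)-2-acetyl-3-formylcyclopentane-1,1-dicarboxylate
Product: 7 diethyl (2S,3S)-2-acetyl-3-ethenylcyclopentane-1,1-dicarboxylate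
Conditions: CH2I2, Zn, Ti(OiPr)4, THF, rt
Reagents that add atoms: diiodomethane, ICI
Why: Takai–Lombardo-type methylenation: the zinc–titanium methylene reagent reacts with the aldehyde much faster than with the ketone and is not basic, so the α-stereocentre is neither epimerised nor lost by retro-Michael cleavage.

Step 4
Reactants: 7 diethyl (2S,3S)-2-acetyl-3-ethenylcyclopentane-1,1-dicarboxylate
Product: 9 diethyl (2S,3S)-2-acetyl-3-(2-hydroxyethyl)cyclopentane-1,1-dicarboxylate, via catechol boronate 8 (not isolated)
Conditions: catecholborane, RhCl(PPh3)3 (2 mol %), THF, rt; then H2O2, pH 7 buffer, 0 °C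
Reagents that add atoms: hydrogen peroxide, OO
Why: Rhodium-catalysed hydroboration–oxidation: with the catalyst the B–H bond adds to the terminal alkene (boron on the end carbon) faster than catecholborane reduces the ketone, and the C–B bond is oxidised to the primary alcohol.

Step 5
Reactants: 9 diethyl (2S,3S)-2-acetyl-3-(2-hydroxyethyl)cyclopentane-1,1-dicarboxylate
Product: 10 diethyl (2S,3S)-2-acetyl-3-{2-[tri(propan-2-yl)silyloxy]ethyl}cyclopentane-1,1-dicarboxylate
Conditions: iPr3SiCl, imidazole, DMF, rt
Reagents that add atoms: chlorotri(propan-2-yl)silane, CC(C)[Si](Cl)(C(C)C)C(C)C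
Why: Silyl ether formation at the only hydroxyl; the triisopropylsilyl group is chosen to survive hydroxide, Lewis acid, amide base, hydride and hot phosphine/CBr4 later on.

Step 6
Reactants: 10 diethyl (2S,3S)-2-acetyl-3-{2-[tri(propan-2-yl)silyloxy]ethyl}cyclopentane-1,1-dicarboxylate
Product: 11 (2S,3S)-2-acetyl-3-{2-[tri(propan-2-yl)silyloxy]ethyl}cyclopentane-1,1-dicarboxylic acid
Conditions: LiOH, THF–MeOH–H2O, 50 °C; then 1 M HCl, 0 °C
Reagents that add atoms: lithium hydroxide, [Li+].[OH-]
Why: Ester saponification; the geminal diacid is kept so that one carboxyl is necessarily cis to the acetyl group, and base can only return the ketone α-carbon to the trans arrangement it already has.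

Step 7
Reactants: 11 (2S,3S)-2-acetyl-3-{2-[tri(propan-2-yl)silyloxy]ethyl}cyclopentane-1,1-dicarboxylic acid
Product: 14 allyl lactone (3R,3aS,4S,6aR)-3-methyl-3-(prop-2-en-1-yl)-4-{2-[tri(propan-2-yl)silyloxy]ethyl}hexahydro-1H-cyclopenta[c]furan-1-one, via hydroxy lactone acid 12 (not isolated), via carboxy lactone 13 (not isolated)
Conditions: allylSiMe3, Me3SiOTf (30 mol %), CH2Cl2–MeCN, −40 → 0 °C; aqueous work-up; then toluene, 110 °C
Reagents that add atoms: allyltrimethylsilane, C=CC[Si](C)(C)C
Why: Hosomi–Sakurai allylation of a cyclic acyloxocarbenium ion: the cis carboxyl closes onto the activated ketone, ionisation gives the cis-fused bicyclic cation and the allylsilane should add on its convex face, anti to ring B, which sets the lactone C–O carbon (3R) with methyl syn and allyl anti to ring B; the remaining β-carboxy lactone loses CO2 on heating and can only be protonated to the cis-fused lactone.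

Step 8
Reactants: 14 allyl lactone
Product: 15 α-bromo allyl lactone (3R,3aR,4S,6aS)-6a-bromo-3-methyl-3-(prop-2-en-1-yl)-4-{2-[tri(propan-2-yl)silyloxy]ethyl}hexahydro-1H-cyclopenta[c]furan-1-one
Conditions: LiN(iPr)2, THF, −78 °C; then BrCl2C–CCl2Br, −78 °C
Reagents that add atoms: 1,2-dibromo-1,1,2,2-tetrachloroethane, ClC(Cl)(Br)C(Cl)(Cl)Br
Why: Enolate bromination: the lactone α-hydrogen is the only acidic one, and the cis ring fusion leaves bromine no choice but the convex face (this centre becomes trigonal again in step 11).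

Step 9
Reactants: 15 α-bromo allyl lactone
Product: 17 bromo lactone alcohol (3R,3aR,4S,6aS)-6a-bromo-3-(3-hydroxypropyl)-3-methyl-4-{2-[tri(propan-2-yl)silyloxy]ethyl}hexahydro-1H-cyclopenta[c]furan-1-one, via B-alkyl-9-BBN adduct 16 (not isolated)
Conditions: 9-BBN, THF, 0 °C → rt; then H2O2, pH 7 buffer, 0 °C
Reagents that add atoms: hydrogen peroxide, OO
Why: Hydroboration–oxidation: 9-BBN adds to the terminal alkene with boron on the end carbon and leaves the tertiary bromide and the lactone alone; buffered peroxide gives the primary alcohol.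

Step 10
Reactants: 17 bromo lactone alcohol
Product: 18 α-bromo lactone aldehyde 3-[(3R,3aR,4S,6aS)-6a-bromo-3-methyl-1-oxo-4-{2-[tri(propan-2-yl)silyloxy]ethyl}hexahydro-1H-cyclopenta[c]furan-3-yl]propanal
Conditions: Dess–Martin periodinane, CH2Cl2, rt
Reagents that add atoms: none
Why: Dess–Martin oxidation of the primary alcohol under neutral conditions that do not touch the tertiary α-bromo lactone or the silyl ether.

Step 11
Reactants: 18 α-bromo lactone aldehyde
Product: 20 tricyclic β-hydroxy lactone (3S,3aS,4R,7S,7aR; 7-hydroxyl equatorial and syn to the lactone carbonyl), via samarium enolate 19 (not isolated)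
Conditions: SmI2 (2.5 equiv), THF, −78 °C; then pH 7 buffer
Reagents that add atoms: none
Why: Two electrons from SmI2 cleave the tertiary C–Br bond and give a trivalent samarium enolate that is trigonal at the angular carbon; it adds to the aldehyde on the three-carbon arm and the samarium aldolate is protonated on work-up. The closest known reaction type is the samarium diiodide-promoted intramolecular Reformatsky reaction. Ring C closes by a 6-exo-trig aldol addition (6-enolexo) that bridges the α- and γ-carbons of the lactone and gives the 6-oxabicyclo[3.2.1]octan-7-one. The angular quaternary carbon (7aR) is fixed by the cis fusion of rings B and D, since the arm sits on the lactone face anti to ring B and reaches the enolate only there, which makes the B/C junction trans; the carbinol carbon (7S) is fixed by a chair transition state in which samarium bridges the enolate and aldehyde oxygens and holds the hydroxyl equatorial and syn to the lactone carbonyl. The step needs electron transfer to the C–Br bond and not to the aldehyde, and bond formation before protonation; the α-bromo lactone is reduced far faster than an aliphatic aldehyde at −78 °C and no proton source is present.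

Step 12
Reactants: 20 tricyclic β-hydroxy lactone
Product: 21 tricyclic β-keto lactone (3S,3aS,4R,7aR; C7 ketone)
Conditions: Dess–Martin periodinane, CH2Cl2, rt
Reagents that add atoms: none
Why: Dess–Martin oxidation of the secondary alcohol; the ketone so formed has no hydrogen on the carbon between the two carbonyl groups, so the quaternary centre cannot be lost by enolisation.

Step 13
Reactants: 21 tricyclic β-keto lactone
Product: 22 tricyclic axial alcohol (3S,3aS,4R,7R,7aR; 7-hydroxyl axial and anti to the lactone carbonyl)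
Conditions: LiBH(s-Bu)3, THF, −78 °C; then AcOH, −78 °C
Reagents that add atoms: none
Why: Diastereoselective ketone reduction: the bulky hydride should approach along the equatorial trajectory, as in reductions of 3-keto-4,4-dimethyl terpenoids, and give the axial alcohol (7R), while the hindered lactone is not reduced at −78 °C.

Step 14
Reactants: 22 tricyclic axial alcohol
Product: 23 tricyclic bromide (3S,3aS,4R,7S,7aS; 7-bromine equatorial)
Conditions: CBr4, PPh3, toluene, 70 °C
Reagents that add atoms: tetrabromomethane, BrC(Br)(Br)Br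
Why: Appel reaction: bromide displaces the axial oxyphosphonium group with inversion (7S), which puts bromine equatorial and syn to the lactone carbonyl as in the target, in the way axial 3-hydroxy-4,4-dimethyl terpenoids give equatorial bromides.

Step 15
Reactants: 23 tricyclic bromide
Product: 24 bromo lactone with free 2-hydroxyethyl arm (3S,3aS,4R,7S,7aS)
Conditions: HF·pyridine, THF, 0 °C → rt
Reagents that add atoms: none
Why: Fluoride cleavage of the silyl ether under acidic buffering, which avoids base-induced elimination of the secondary bromide.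

Step 16
Reactants: 24 bromo lactone with free 2-hydroxyethyl arm
Product: 26 bromo lactone acetic acid (3S,3aS,4R,7S,7aS; arm CH2CO2H), via aldehyde 25 (not isolated)
Conditions: TEMPO (20 mol %), PhI(OAc)2, MeCN–H2O, rt
Reagents that add atoms: water, O
Why: Nitroxyl-catalysed oxidation of the primary alcohol through the aldehyde hydrate to the acid; the acid is the handle for removing the terminal carbon, since the ring A carbinol is best made by joining the CH2 next to ring B to a ketone.

Step 17
Reactants: 26 bromo lactone acetic acid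
Product: 27 bromo lactone iodide (3R,3aS,4R,7S,7aS; arm CH2I)
Conditions: PhI(OAc)2, I2, cyclohexane, hν, 80 °C
Reagents that add atoms: iodine, II
Why: Hunsdiecker-type decarboxylative iodination: the acyl hypoiodite loses CO2 to give the primary radical, which is trapped by iodine; the secondary bromide and the lactone are inert.

Step 18
Reactants: 28 6-methylhept-5-en-2-one
Product: 29 4-[(2R)-3,3-dimethyloxiran-2-yl]butan-2-one
Conditions: D-fructose-derived ketone catalyst (30 mol %), KHSO5, K2CO3, n-Bu4NHSO4, MeCN–dimethoxymethane–aq. buffer (pH 10.5), 0 °C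
Reagents that add atoms: potassium peroxymonosulfate, [K+].[O-]S(=O)(=O)OO
Why: Shi epoxidation: the chiral dioxirane delivers oxygen to one face of the trisubstituted alkene through a spiro transition state and sets the (R)-epoxide carbon.

Step 19
Reactants: 29 4-[(2R)-3,3-dimethyloxiran-2-yl]butan-2-one
Product: 30 trimethyl({4-[(2R)-3,3-dimethyloxiran-2-yl]but-1-en-2-yl}oxy)silane
Conditions: LiN(iPr)2, Me3SiCl, THF, −78 °C
Reagents that add atoms: chlorotrimethylsilane, C[Si](C)(C)Cl
Why: Kinetic enolate formation at the methyl group and O-silylation give the terminal silyl enol ether; the epoxide does not react at −78 °C.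

Step 20
Reactants: 30 trimethyl({4-[(2R)-3,3-dimethyloxiran-2-yl]but-1-en-2-yl}oxy)silane
Product: 32 (4R)-4-hydroxy-3,3-dimethylcyclohexan-1-one, via silyl ether 31 (not isolated)
Conditions: BF3·OEt2 (20 mol %), CH2Cl2, −78 °C; then 1 M HCl, THF
Reagents that add atoms: none
Why: Epoxide-initiated cation–olefin cyclization: the Lewis acid opens the epoxide at the tertiary carbon, the silyl enol ether closes the six-membered ring there (6-endo with respect to the epoxide), and the C–O bond of the stereocentre is never broken (R retained).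

Step 21
Reactants: 32 (4R)-4-hydroxy-3,3-dimethylcyclohexan-1-one
Product: 33 (4S)-4-bromo-3,3-dimethylcyclohexan-1-one
Conditions: CBr4, PPh3, toluene, 60 °C
Reagents that add atoms: tetrabromomethane, BrC(Br)(Br)Br
Why: Appel reaction: inversion at the secondary carbinol gives the (S)-bromide; the free ring can flip to present the leaving group axially.

Step 22
Reactants: 27 bromo lactone iodide; 33 (4S)-4-bromo-3,3-dimethylcyclohexan-1-one
Product: 34 target CNP0282702.2
Conditions: SmI2 (2.2 equiv), NiI2 (2 mol %), THF, 0 °C → rt; then pH 7 buffer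
Reagents that add atoms: none
Why: Samarium Barbier reaction: the primary iodide is reduced to the alkylsamarium far faster than the secondary bromides, and it should add to the ketone along the equatorial trajectory because the axial methyl group at C3 blocks the axial one, so that in the chair with equatorial bromine the new hydroxyl is axial and cis to bromine (1S).

**Compound list**

1 | 2-methylfuran | Cc1ccco1 | starting material
2 | (2Z)-4-oxopent-2-enal (not isolated) | CC(=O)/C=C\C=O | intermediate
3 | (2E)-4-oxopent-2-enal | CC(=O)/C=C/C=O | intermediate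
4 | diethyl 2-(2-bromoethyl)propanedioate | CCOC(=O)C(CCBr)C(=O)OCC | starting material
5 | diethyl 2-(2-bromoethyl)-2-[(3S)-1,4-dioxopentan-3-yl]propanedioate (acyclic Michael adduct, not isolated) | O=CC[C@H](C(C)=O)C(CCBr)(C(=O)OCC)C(=O)OCC | intermediate
6 | diethyl (2S,3R)-2-acetyl-3-formylcyclopentane-1,1-dicarboxylate | O=C[C@@H]1CCC(C(=O)OCC)(C(=O)OCC)[C@H]1C(C)=O | intermediate
7 | diethyl (2S,3S)-2-acetyl-3-ethenylcyclopentane-1,1-dicarboxylate | C=C[C@@H]1CCC(C(=O)OCC)(C(=O)OCC)[C@H]1C(C)=O | intermediate
8 | diethyl (2S,3R)-2-acetyl-3-[2-(1,3,2-benzodioxaborol-2-yl)ethyl]cyclopentane-1,1-dicarboxylate (catechol boronate, not isolated) | B1(CC[C@@H]2CCC(C(=O)OCC)(C(=O)OCC)[C@H]2C(C)=O)Oc2ccccc2O1 | intermediate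
9 | diethyl (2S,3S)-2-acetyl-3-(2-hydroxyethyl)cyclopentane-1,1-dicarboxylate | OCC[C@@H]1CCC(C(=O)OCC)(C(=O)OCC)[C@H]1C(C)=O | intermediate
10 | diethyl (2S,3S)-2-acetyl-3-{2-[tri(propan-2-yl)silyloxy]ethyl}cyclopentane-1,1-dicarboxylate | CC(C)[Si](C(C)C)(C(C)C)OCC[C@@H]1CCC(C(=O)OCC)(C(=O)OCC)[C@H]1C(C)=O | intermediate
11 | (2S,3S)-2-acetyl-3-{2-[tri(propan-2-yl)silyloxy]ethyl}cyclopentane-1,1-dicarboxylic acid | CC(C)[Si](C(C)C)(C(C)C)OCC[C@@H]1CCC(C(=O)O)(C(=O)O)[C@H]1C(C)=O | intermediate
12 | (3aS,4S,6aR)-3-hydroxy-3-methyl-1-oxo-4-{2-[tri(propan-2-yl)silyloxy]ethyl}hexahydro-1H-cyclopenta[c]furan-6a-carboxylic acid (hydroxy lactone acid, both C3 epimers, not isolated) | CC(C)[Si](C(C)C)(C(C)C)OCC[C@@H]1CC[C@@]2(C(=O)O)C(=O)OC(C)(O)[C@@H]12 | intermediate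
13 | (3R,3aS,4S,6aR)-3-methyl-1-oxo-3-(prop-2-en-1-yl)-4-{2-[tri(propan-2-yl)silyloxy]ethyl}hexahydro-1H-cyclopenta[c]furan-6a-carboxylic acid (carboxy lactone, not isolated) | CC(C)[Si](C(C)C)(C(C)C)OCC[C@@H]1CC[C@@]2(C(=O)O)C(=O)O[C@](C)(CC=C)[C@@H]12 | intermediate
14 | (3R,3aS,4S,6aR)-3-methyl-3-(prop-2-en-1-yl)-4-{2-[tri(propan-2-yl)silyloxy]ethyl}hexahydro-1H-cyclopenta[c]furan-1-one (cis-fused; allyl anti to ring B) | CC(C)[Si](C(C)C)(C(C)C)OCC[C@@H]1CC[C@H]2C(=O)O[C@](C)(CC=C)[C@@H]12 | intermediate
15 | (3R,3aR,4S,6aS)-6a-bromo-3-methyl-3-(prop-2-en-1-yl)-4-{2-[tri(propan-2-yl)silyloxy]ethyl}hexahydro-1H-cyclopenta[c]furan-1-one | CC(C)[Si](C(C)C)(C(C)C)OCC[C@@H]1CC[C@@]2(Br)C(=O)O[C@](C)(CC=C)[C@@H]12 | intermediate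
16 | B-alkyl-9-borabicyclo[3.3.1]nonane adduct of 15 (boron on the terminal carbon of the former allyl group, not isolated) | CC(C)[Si](C(C)C)(C(C)C)OCC[C@@H]1CC[C@@]2(Br)C(=O)O[C@](C)(CCCB3C4CCCC3CCC4)[C@@H]12 | intermediate
17 | (3R,3aR,4S,6aS)-6a-bromo-3-(3-hydroxypropyl)-3-methyl-4-{2-[tri(propan-2-yl)silyloxy]ethyl}hexahydro-1H-cyclopenta[c]furan-1-one | CC(C)[Si](C(C)C)(C(C)C)OCC[C@@H]1CC[C@@]2(Br)C(=O)O[C@](C)(CCCO)[C@@H]12 | intermediate
18 | 3-[(3R,3aR,4S,6aS)-6a-bromo-3-methyl-1-oxo-4-{2-[tri(propan-2-yl)silyloxy]ethyl}hexahydro-1H-cyclopenta[c]furan-3-yl]propanal (key-step precursor) | CC(C)[Si](C(C)C)(C(C)C)OCC[C@@H]1CC[C@@]2(Br)C(=O)O[C@](C)(CCC=O)[C@@H]12 | intermediate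
19 | diiodosamarium enolate of 18 (O-bound, angular carbon trigonal, not isolated) | CC(C)[Si](C(C)C)(C(C)C)OCC[C@@H]1CCC2=C(O[Sm](I)I)O[C@](C)(CCC=O)[C@@H]12 | intermediate
20 | tricyclic β-hydroxy lactone, (3S,3aS,4R,7S,7aR)-7-hydroxy-4-methyl-3-{2-[tri(propan-2-yl)silyloxy]ethyl} trans-hydrindane with lactone bridge C7a–C(=O)–O–C4; hydroxyl equatorial, syn to the lactone carbonyl (key-step product) | CC(C)[Si](C(C)C)(C(C)C)OCC[C@@H]1CC[C@]23C(=O)O[C@](C)(CC[C@@H]2O)[C@@H]13 | intermediate
21 | tricyclic β-keto lactone, (3S,3aS,4R,7aR), C7 ketone | CC(C)[Si](C(C)C)(C(C)C)OCC[C@@H]1CC[C@]23C(=O)O[C@](C)(CCC2=O)[C@@H]13 | intermediate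
22 | tricyclic axial alcohol, (3S,3aS,4R,7R,7aR), C7 epimer of 20 | CC(C)[Si](C(C)C)(C(C)C)OCC[C@@H]1CC[C@]23C(=O)O[C@](C)(CC[C@H]2O)[C@@H]13 | intermediate
23 | tricyclic bromide, (3S,3aS,4R,7S,7aS), bromine equatorial, arm as triisopropylsilyl ether | CC(C)[Si](C(C)C)(C(C)C)OCC[C@@H]1CC[C@]23C(=O)O[C@](C)(CC[C@@H]2Br)[C@@H]13 | intermediate
24 | tricyclic bromide with 2-hydroxyethyl arm, (3S,3aS,4R,7S,7aS) | OCC[C@@H]1CC[C@]23C(=O)O[C@](C)(CC[C@@H]2Br)[C@@H]13 | intermediate
25 | tricyclic bromide with 2-oxoethyl arm, (3S,3aS,4R,7S,7aS) (not isolated) | O=CC[C@@H]1CC[C@]23C(=O)O[C@](C)(CC[C@@H]2Br)[C@@H]13 | intermediate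
26 | tricyclic bromide with carboxymethyl arm, (3S,3aS,4R,7S,7aS) | OC(=O)C[C@@H]1CC[C@]23C(=O)O[C@](C)(CC[C@@H]2Br)[C@@H]13 | intermediate
27 | tricyclic bromide with iodomethyl arm, (3R,3aS,4R,7S,7aS) | IC[C@@H]1CC[C@]23C(=O)O[C@](C)(CC[C@@H]2Br)[C@@H]13 | intermediate
28 | 6-methylhept-5-en-2-one | CC(=O)CCC=C(C)C | starting material
29 | 4-[(2R)-3,3-dimethyloxiran-2-yl]butan-2-one | CC(=O)CC[C@H]1OC1(C)C | intermediate
30 | trimethyl({4-[(2R)-3,3-dimethyloxiran-2-yl]but-1-en-2-yl}oxy)silane | C=C(O[Si](C)(C)C)CC[C@H]1OC1(C)C | intermediate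
31 | (4R)-3,3-dimethyl-4-(trimethylsilyloxy)cyclohexan-1-one (not isolated) | CC1(C)CC(=O)CC[C@H]1O[Si](C)(C)C | intermediate
32 | (4R)-4-hydroxy-3,3-dimethylcyclohexan-1-one | CC1(C)CC(=O)CC[C@H]1O | intermediate
33 | (4S)-4-bromo-3,3-dimethylcyclohexan-1-one | CC1(C)CC(=O)CC[C@@H]1Br | intermediate
34 | CNP0282702.2: (3S,3aS,4R,7S,7aS)-7-bromo-3-{[(1S,4S)-4-bromo-1-hydroxy-3,3-dimethylcyclohexyl]methyl}-4-methyl trans-hydrindane with lactone bridge C7a–C(=O)–O–C4 | CC1(C)C[C@@](O)(C[C@@H]2CC[C@]34C(=O)O[C@](C)(CC[C@@H]3Br)[C@@H]24)CC[C@@H]1Br | target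

**Step count.** Total: 22 steps. Longest linear sequence: 18 steps (steps 1–17 and 22); steps 18–21 make the ring A ketone.

**Steps most likely to fail**

Step 22. The ketone may react through both chair forms, which would give poor facial selectivity at the ring A carbinol. Electron transfer may also go to the secondary C–Br bonds or to the ketone and not to the C–I bond. Fallback, from 27 back to 34: displacement of iodide with PhSO2Na gives the phenyl sulfone F5. Its lithio derivative (LiN(iPr)2, THF, −78 °C) adds to ketone 33 at low temperature, where the chair with equatorial bromine is the most populated, and gives the β-hydroxy sulfone F6. Reductive desulfonylation (Na(Hg), Na2HPO4, MeOH, −20 °C) then gives the target 34.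

Step 14. The axial oxyphosphonium group may be lost by E2 elimination toward C6, or substitution at this neopentyl-type carbon may not take place. Fallback, from 20 back to 23: the equatorial alcohol 20 is converted with SOBr2 into the bromosulfite F4, and TiBr4 collapses it to bromide 23 with retention by front-side delivery of bromide inside an ion pair (titanium-promoted stereoretentive halogenation of cyclic secondary alcohols). Steps 12 and 13 are then not needed.

Step 11. The samarium enolate may be protonated before it reaches the aldehyde (plain debromination), the bridged aldolate may reopen by retro-aldol cleavage, or electrons may go to the aldehyde. Fallback, from 18 back to 21: the aldehyde is condensed with NH2OH·HCl/pyridine to the oxime F1 and dehydrated to the nitrile F2. An intramolecular Blaise reaction (activated Zn, THF, reflux) joins the zinc enolate to the nitrile irreversibly and without a carbinol stereocentre. Hydrolysis of the ketimine F3 with aqueous HCl gives the β-keto lactone 21, so step 12 falls away.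

Further compounds
F1 | step 11 | oxime of aldehyde 18 | CC(C)[Si](C(C)C)(C(C)C)OCC[C@@H]1CC[C@@]2(Br)C(=O)O[C@](C)(CCC=NO)[C@@H]12
F2 | step 11 | nitrile from 18 (3-cyanoethyl arm in place of 3-oxopropyl) | CC(C)[Si](C(C)C)(C(C)C)OCC[C@@H]1CC[C@@]2(Br)C(=O)O[C@](C)(CCC#N)[C@@H]12
F3 | step 11 | tricyclic C7 ketimine (imine of 21) | CC(C)[Si](C(C)C)(C(C)C)OCC[C@@H]1CC[C@]23C(=O)O[C@](C)(CCC2=N)[C@@H]13
F4 | step 14 | bromosulfite of alcohol 20 | CC(C)[Si](C(C)C)(C(C)C)OCC[C@@H]1CC[C@]23C(=O)O[C@](C)(CC[C@@H]2OS(=O)Br)[C@@H]13
F5 | step 22 | phenyl sulfone from iodide 27 | O=S(=O)(C[C@@H]1CC[C@]23C(=O)O[C@](C)(CC[C@@H]2Br)[C@@H]13)c1ccccc1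
F6 | step 22 | β-hydroxy sulfone (target with PhSO2 on the CH between ring B and ring A) | CC1(C)C[C@@](O)(C([C@@H]2CC[C@]34C(=O)O[C@](C)(CC[C@@H]3Br)[C@@H]24)S(=O)(=O)c2ccccc2)CC[C@@H]1Br
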